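**Retrosynthetic overview**

- Target 28 comes from 27 by BCl3 cleavage of three benzyl ethers and one isopropyl ether; 27 comes from phenol 23 by acetyl introduction on ring B (Br/Li exchange) and Houben–Hoesch butyrylation at the one free carbon of ring A.
- Ring A of 23 is disconnected by a Danheiser benzannulation into cyclobutenone 15 (supplies ring A carbons 1, 2, 5 and 6, with ring B already on the benzylic carbon at carbon 5) and 1-methoxypropyne 18 (supplies carbons 3 and 4).
- Feature used: with ring A numbered from the butyryl-bearing carbon as carbon 1, the methyl of carbon 3 and the methoxy of carbon 4 sit on neighbouring carbons, as the two ends of 1-methoxypropyne; the oxygens on carbons 2, 4 and 6 alternate as ketene carbonyl, ynol ether and enol ether oxygen of an alkoxyvinylketene, with bridge-bearing carbon 5 as the ketene alpha carbon.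
- 15 comes from ketene and ynol ether 14; 14 from benzylic bromide 7 and lithium isopropoxyacetylide (from trichloroethylene); 7 from 2-methylphloroglucinol.
- Ring order: ring B is bought; the four-membered ring is made in step 8; ring A is closed in step 10.

Key step: step 10

**Remarks on the chemistry**

- Numbering: ring A carries butyryl on carbon 1, OH on carbon 2, CH3 on carbon 3, OCH3 on carbon 4, the bridge CH2 on carbon 5 and OH on carbon 6. Ring B carries the bridge CH2 on carbon 1, OH on carbon 2, CH3 on carbon 3, OH on carbon 4, acetyl on carbon 5 and OH on carbon 6.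
- The oxygen on carbon 6 of ring A is carried as an isopropyl ether. BCl3 cleaves aryl isopropyl and benzyl ethers but should spare the unchelated methyl ether on carbon 4 at low temperature. A small primary alkyl ether on carbon 6 could not be told apart from that methyl ether once the hydroxyl on carbon 2 occupies the carbonyl chelate.
- Carbon 5 of ring B is carried as a bromide from step 3 to step 11. With no free ring position, the electron-rich benzylic bromide 7 cannot alkylate itself, ring A is the only arene that can react in step 12, and the acetyl group enters exactly at carbon 5 of ring B.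
- Assumption: ketene is delivered as a gas from a ketene generator (acetone pyrolysis).

**Route**

Step 1
Reactants: 1 2-methylphloroglucinol
Product: 3 2,4,6-trihydroxy-3-methylbenzaldehyde, via aryl iminium chloride 2 (not isolated)
Conditions: POCl3, DMF, EtOAc, 0 °C → rt; then H2O, 60 °C
Reagents that add atoms: N,N-dimethylformamide CN(C)C=O; water O
Why: Vilsmeier–Haack formylation of the very nucleophilic phloroglucinol ring at one of its two equivalent free carbons, the iminium group then deactivating the ring against a second attack.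

Step 2
Reactants: 3 2,4,6-trihydroxy-3-methylbenzaldehyde
Product: 4 2,4,6-tris(benzyloxy)-3-methylbenzaldehyde
Conditions: BnBr (3.5 equiv), K2CO3, DMF, 60 °C
Reagents that add atoms: benzyl bromide BrCc1ccccc1
Why: Williamson etherification, in which the formyl group lowers the carbon nucleophilicity of the phenoxide so that O-benzylation should dominate.

Step 3
Reactants: 4 2,4,6-tris(benzyloxy)-3-methylbenzaldehyde
Product: 5 3-bromo-2,4,6-tris(benzyloxy)-5-methylbenzaldehyde
Conditions: NBS, MeCN, 0 °C → rt, dark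
Reagents that add atoms: N-bromosuccinimide O=C1CCC(=O)N1Br
Why: Electrophilic aromatic bromination at the only free ring carbon, which is activated by three alkoxy groups, under ionic conditions that leave the aryl methyl group untouched.

Step 4
Reactants: 5 3-bromo-2,4,6-tris(benzyloxy)-5-methylbenzaldehyde
Product: 6 [3-bromo-2,4,6-tris(benzyloxy)-5-methylphenyl]methanol
Conditions: NaBH4, THF/MeOH, 0 °C
Reagents that add atoms: none
Why: Hydride reduction of the aldehyde, to which aryl bromide and benzyl ethers are inert.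

Step 5
Reactants: 6 [3-bromo-2,4,6-tris(benzyloxy)-5-methylphenyl]methanol
Product: 7 1-bromo-3-(bromomethyl)-2,4,6-tris(benzyloxy)-5-methylbenzene
Conditions: CBr4, PPh3, CH2Cl2, 0 °C; used without storage
Reagents that add atoms: tetrabromomethane BrC(Br)(Br)Br
Why: Appel bromination under neutral conditions, the fully substituted ring ruling out Friedel–Crafts self-condensation of the reactive benzylic bromide.

Step 6
Reactants: 8 trichloroethylene, 9 propan-2-ol
Product: 11 (E)-1,2-dichloro-1-(propan-2-yloxy)ethene, via dichloroacetylene 10 (not isolated)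
Conditions: KH, THF, 0 °C; then 8, −50 °C → rt
Reagents that add atoms: none
Why: Alkoxide-induced dehydrochlorination of trichloroethylene to dichloroacetylene and anti addition of isopropanol across it, the standard entry to 1,2-dichlorovinyl ethers.

Step 7
Reactants: 11 (E)-1,2-dichloro-1-(propan-2-yloxy)ethene, 7 1-bromo-3-(bromomethyl)-2,4,6-tris(benzyloxy)-5-methylbenzene
Product: 14 1-bromo-2,4,6-tris(benzyloxy)-3-methyl-5-[3-(propan-2-yloxy)prop-2-yn-1-yl]benzene, via chloro(isopropoxy)acetylene 12 (not isolated), via lithium isopropoxyacetylide 13 (not isolated)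
Conditions: 11 (1.5 equiv), n-BuLi (2.9 equiv), THF, −78 → −40 °C; then 7 (1.0 equiv), DMPU, −78 °C → rt
Reagents that add atoms: none
Why: n-BuLi eliminates HCl and exchanges the remaining chlorine to give the lithium alkoxyacetylide, which is alkylated by the benzylic bromide in an SN2 reaction, with n-BuLi kept limiting so that the aryl bromide is not exchanged.

Step 8
Reactants: 14 1-bromo-2,4,6-tris(benzyloxy)-3-methyl-5-[3-(propan-2-yloxy)prop-2-yn-1-yl]benzene
Product: 15 2-{[3-bromo-2,4,6-tris(benzyloxy)-5-methylphenyl]methyl}-3-(propan-2-yloxy)cyclobut-2-en-1-one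
Conditions: ketene (gas, excess), CH2Cl2, 0 °C → rt
Reagents that add atoms: ketene C=C=O
Why: (2+2) cycloaddition of ketene with the electron-rich ynol ether, the nucleophilic benzyl-bearing alkyne carbon attacking the ketene carbonyl carbon so that the benzyl group ends on carbon 2 and the isopropoxy group on carbon 3 of the cyclobutenone.

Step 9
Reactants: 16 2-chloro-1,1-dimethoxyethane
Product: 18 1-methoxypropyne, via sodium methoxyacetylide 17 (not isolated)
Conditions: NaNH2 (3 equiv), liquid NH3, −33 °C; then MeI, −60 → −33 °C; distillation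
Reagents that add atoms: iodomethane CI
Why: Classical alkynyl ether synthesis in which NaNH2 removes methanol and HCl from the chloroacetal and deprotonates the alkyne, the sodium acetylide then being C-methylated in the same flask.

Step 10
Reactants: 15 2-{[3-bromo-2,4,6-tris(benzyloxy)-5-methylphenyl]methyl}-3-(propan-2-yloxy)cyclobut-2-en-1-one, 18 1-methoxypropyne
Product: 23 4-{[3-bromo-2,4,6-tris(benzyloxy)-5-methylphenyl]methyl}-3-methoxy-2-methyl-5-(propan-2-yloxy)phenol, via vinylketene 19 (not isolated), via vinylcyclobutenone 20 (not isolated), via dienylketene 21 (not isolated), via cyclohexadienone 22 (not isolated)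
Conditions: 18 (3 equiv), PhMe, sealed tube, 120 °C
Reagents that add atoms: none
Why: Heating opens 15 by a four-electron electrocyclic reaction to vinylketene 19, which adds 18 in a (2+2) sense to give 20 (new bonds between carbons 2 and 3 and between carbons 4 and 5 of ring A), and 20 opens again to dienylketene 21, which closes to dienone 22 and tautomerises to phenol 23. The closest known reaction type is the Danheiser benzannulation of cyclobutenones with alkoxyalkynes. Ring A is closed by a thermal disrotatory six-electron electrocyclisation that remakes the bond between carbons 1 and 2 broken in the first opening. The product has no stereocentre; the quaternary centre of 20 is transient, and reversible opening of 20 should funnel material through the dienylketene isomer with ketene and vinyl groups cis. Only one orientation of the alkyne on the ketene leads to 23, and the oxygen lone pair of 18 secures it by making the methyl-bearing carbon the nucleophile that attacks the ketene carbonyl carbon, so methyl ends next to the new hydroxyl and methoxy next to the bridge-bearing carbon 5. The conditions are neutral, so benzyl ethers, aryl bromide and enol ether should survive, and the methoxy group of 18 has no beta hydrogen for retro-ene loss at this temperature.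

Step 11
Reactants: 23 4-{[3-bromo-2,4,6-tris(benzyloxy)-5-methylphenyl]methyl}-3-methoxy-2-methyl-5-(propan-2-yloxy)phenol
Product: 25 1-[2,4,6-tris(benzyloxy)-3-{[4-hydroxy-2-methoxy-3-methyl-6-(propan-2-yloxy)phenyl]methyl}-5-methylphenyl]ethan-1-one, via dilithiated phenoxide 24 (not isolated)
Conditions: n-BuLi (2.1 equiv), THF, −78 °C; then MeC(O)N(OMe)Me (3 equiv), −78 → 0 °C; aq NH4Cl
Reagents that add atoms: N-methoxy-N-methylacetamide CON(C)C(C)=O
Why: The first equivalent of n-BuLi deprotonates the phenol and the second effects bromine–lithium exchange, and the resulting 2,6-dialkoxyaryllithium is acylated by the Weinreb amide, whose chelated tetrahedral adduct prevents over-addition.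

Step 12
Reactants: 25 1-[2,4,6-tris(benzyloxy)-3-{[4-hydroxy-2-methoxy-3-methyl-6-(propan-2-yloxy)phenyl]methyl}-5-methylphenyl]ethan-1-one
Product: 27 1-[3-{[3-acetyl-2,4,6-tris(benzyloxy)-5-methylphenyl]methyl}-6-hydroxy-4-methoxy-5-methyl-2-(propan-2-yloxy)phenyl]butan-1-one, via ketiminium chloride 26 (not isolated)
Conditions: PrCN, ZnCl2, HCl (g), Et2O, 0 °C; then H2O, 80 °C
Reagents that add atoms: butyronitrile CCCC#N; water O
Why: Houben–Hoesch acylation, the classical way to acylate phloroglucinol-type phenols and their ethers, which can only occur at carbon 1 of ring A because ring B is fully substituted and deactivated by its acetyl group, followed by hydrolysis of the ketiminium salt.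

Step 13
Reactants: 27 1-[3-{[3-acetyl-2,4,6-tris(benzyloxy)-5-methylphenyl]methyl}-6-hydroxy-4-methoxy-5-methyl-2-(propan-2-yloxy)phenyl]butan-1-one
Product: 28 1-[3-[(3-acetyl-2,4,6-trihydroxy-5-methylphenyl)methyl]-2,6-dihydroxy-4-methoxy-5-methylphenyl]butan-1-one
Conditions: BCl3 (excess), pentamethylbenzene, CH2Cl2, −78 → 0 °C; then MeOH/H2O
Reagents that add atoms: none
Why: Lewis-acid ether cleavage in which BCl3 removes benzyl groups (trapped by pentamethylbenzene) and the isopropyl group through stabilised carbocations, whereas the methyl ether on carbon 4 of ring A, which can neither ionise nor chelate to a carbonyl, should be kept as long as the mixture is not warmed above 0 °C.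

**Compound list**

1 | 2-methylphloroglucinol (2-methylbenzene-1,3,5-triol) | Cc1c(O)cc(O)cc1O | starting material
2 | [(2,4,6-trihydroxy-3-methylphenyl)methylidene]dimethylammonium chloride | C[N+](C)=Cc1c(O)cc(O)c(C)c1O.[Cl-] | intermediate
3 | 2,4,6-trihydroxy-3-methylbenzaldehyde | O=Cc1c(O)cc(O)c(C)c1O | intermediate
4 | 2,4,6-tris(benzyloxy)-3-methylbenzaldehyde | O=Cc1c(OCc2ccccc2)cc(OCc2ccccc2)c(C)c1OCc1ccccc1 | intermediate
5 | 3-bromo-2,4,6-tris(benzyloxy)-5-methylbenzaldehyde | O=Cc1c(OCc2ccccc2)c(Br)c(OCc2ccccc2)c(C)c1OCc1ccccc1 | intermediate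
6 | [3-bromo-2,4,6-tris(benzyloxy)-5-methylphenyl]methanol | OCc1c(OCc2ccccc2)c(Br)c(OCc2ccccc2)c(C)c1OCc1ccccc1 | intermediate
7 | 1-bromo-3-(bromomethyl)-2,4,6-tris(benzyloxy)-5-methylbenzene | BrCc1c(OCc2ccccc2)c(Br)c(OCc2ccccc2)c(C)c1OCc1ccccc1 | intermediate
8 | trichloroethylene | ClC=C(Cl)Cl | starting material
9 | propan-2-ol | CC(C)O | starting material
10 | dichloroacetylene | ClC#CCl | intermediate
11 | (E)-1,2-dichloro-1-(propan-2-yloxy)ethene | CC(C)O/C(Cl)=C\Cl | intermediate
12 | 1-chloro-2-(propan-2-yloxy)acetylene | ClC#COC(C)C | intermediate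
13 | lithium (propan-2-yloxy)acetylide | [Li]C#COC(C)C | intermediate
14 | 1-bromo-2,4,6-tris(benzyloxy)-3-methyl-5-[3-(propan-2-yloxy)prop-2-yn-1-yl]benzene | CC(C)OC#CCc1c(OCc2ccccc2)c(Br)c(OCc2ccccc2)c(C)c1OCc1ccccc1 | intermediate
15 | 2-{[3-bromo-2,4,6-tris(benzyloxy)-5-methylphenyl]methyl}-3-(propan-2-yloxy)cyclobut-2-en-1-one | CC(C)OC1=C(Cc2c(OCc3ccccc3)c(Br)c(OCc3ccccc3)c(C)c2OCc2ccccc2)C(=O)C1 | intermediate
16 | 2-chloro-1,1-dimethoxyethane (chloroacetaldehyde dimethyl acetal) | COC(CCl)OC | starting material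
17 | sodium methoxyacetylide | [Na]C#COC | intermediate
18 | 1-methoxypropyne | CC#COC | intermediate
19 | 2-{[3-bromo-2,4,6-tris(benzyloxy)-5-methylphenyl]methyl}-3-(propan-2-yloxy)buta-1,3-dien-1-one (vinylketene) | C=C(OC(C)C)C(=C=O)Cc1c(OCc2ccccc2)c(Br)c(OCc2ccccc2)c(C)c1OCc1ccccc1 | intermediate
20 | 4-{[3-bromo-2,4,6-tris(benzyloxy)-5-methylphenyl]methyl}-3-methoxy-2-methyl-4-[1-(propan-2-yloxy)ethenyl]cyclobut-2-en-1-one (racemic) | O=C1C(C)=C(OC)C1(Cc2c(OCc3ccccc3)c(Br)c(OCc3ccccc3)c(C)c2OCc2ccccc2)C(=C)OC(C)C | intermediate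
21 | (3E)-4-{[3-bromo-2,4,6-tris(benzyloxy)-5-methylphenyl]methyl}-3-methoxy-2-methyl-5-(propan-2-yloxy)hexa-1,3,5-trien-1-one (ketene and vinyl cis) | O=C=C(C)/C(OC)=C(\C(=C)OC(C)C)Cc1c(OCc2ccccc2)c(Br)c(OCc2ccccc2)c(C)c1OCc1ccccc1 | intermediate
22 | 4-{[3-bromo-2,4,6-tris(benzyloxy)-5-methylphenyl]methyl}-3-methoxy-2-methyl-5-(propan-2-yloxy)cyclohexa-2,4-dien-1-one | O=C1CC(OC(C)C)=C(Cc2c(OCc3ccccc3)c(Br)c(OCc3ccccc3)c(C)c2OCc2ccccc2)C(OC)=C1C | intermediate
23 | 4-{[3-bromo-2,4,6-tris(benzyloxy)-5-methylphenyl]methyl}-3-methoxy-2-methyl-5-(propan-2-yloxy)phenol | CC(C)Oc1cc(O)c(C)c(OC)c1Cc1c(OCc2ccccc2)c(Br)c(OCc2ccccc2)c(C)c1OCc1ccccc1 | intermediate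
24 | lithium phenoxide of 23 with lithium in place of bromine on ring B | CC(C)Oc1cc(O[Li])c(C)c(OC)c1Cc1c(OCc2ccccc2)c([Li])c(OCc2ccccc2)c(C)c1OCc1ccccc1 | intermediate
25 | 1-[2,4,6-tris(benzyloxy)-3-{[4-hydroxy-2-methoxy-3-methyl-6-(propan-2-yloxy)phenyl]methyl}-5-methylphenyl]ethan-1-one | CC(C)Oc1cc(O)c(C)c(OC)c1Cc1c(OCc2ccccc2)c(C(C)=O)c(OCc2ccccc2)c(C)c1OCc1ccccc1 | intermediate
26 | ketiminium chloride of 27 (C=NH2+ in place of the butyryl C=O) | CCCC(=[NH2+])c1c(O)c(C)c(OC)c(Cc2c(OCc3ccccc3)c(C(C)=O)c(OCc3ccccc3)c(C)c2OCc2ccccc2)c1OC(C)C.[Cl-] | intermediate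
27 | 1-[3-{[3-acetyl-2,4,6-tris(benzyloxy)-5-methylphenyl]methyl}-6-hydroxy-4-methoxy-5-methyl-2-(propan-2-yloxy)phenyl]butan-1-one | CCCC(=O)c1c(O)c(C)c(OC)c(Cc2c(OCc3ccccc3)c(C(C)=O)c(OCc3ccccc3)c(C)c2OCc2ccccc2)c1OC(C)C | intermediate
28 | 1-[3-[(3-acetyl-2,4,6-trihydroxy-5-methylphenyl)methyl]-2,6-dihydroxy-4-methoxy-5-methylphenyl]butan-1-one | CCCC(=O)c1c(O)c(C)c(OC)c(Cc2c(O)c(C)c(O)c(C(C)=O)c2O)c1O | target

**Totals**

Total step count: 13. Longest linear sequence: 11 steps (steps 1, 2, 3, 4, 5, 7, 8, 10, 11, 12, 13).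

**Steps most likely to fail**

1. Step 10. The donor-stabilised cyclobutenone may open too slowly. At the temperature then required, the hindered disubstituted ketene could dimerise or acylate the product phenol faster than it adds to the alkyne (a methanolic K2CO3 wash would return phenol trapped as ester). Fallback: generate the same vinylketene 19 at room temperature by photochemical Wolff rearrangement, the diazo ketone variant of the benzannulation. It sets out from bromide 7. Alkylation of the lithium enolate of N-methoxy-N-methylacetamide (LiN(iPr)2, THF, −78 °C) with 7 should give 3-[3-bromo-2,4,6-tris(benzyloxy)-5-methylphenyl]-N-methoxy-N-methylpropanamide F1. Addition of 1-(propan-2-yloxy)vinyllithium F2 (from isopropyl vinyl ether and t-BuLi, THF, −78 → 0 °C) should give 5-[3-bromo-2,4,6-tris(benzyloxy)-5-methylphenyl]-2-(propan-2-yloxy)pent-1-en-3-one F3. Detrifluoroacetylative diazo transfer (LiN(SiMe3)2, CF3CO2CH2CF3, THF, −78 °C; then MsN3, Et3N, H2O, MeCN) should pass through 3-{[3-bromo-2,4,6-tris(benzyloxy)-5-methylphenyl]methyl}-1,1,1-trifluoro-5-(propan-2-yloxy)hex-5-ene-2,4-dione F4 to 5-[3-bromo-2,4,6-tris(benzyloxy)-5-methylphenyl]-4-diazo-2-(propan-2-yloxy)pent-1-en-3-one F5. Irradiation of this diazo ketone with 18 (Pyrex-filtered Hg lamp, CH2Cl2, rt; then 80 °C) should pass through 19 to 22 and come back to the route at phenol 23.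

2. Step 8. Ketene may oligomerise faster than it adds to the hindered internal ynol ether, and adventitious acid may hydrate the ynol ether. Fallback: use the more electrophilic dichloroketene and then remove the chlorines. It sets out from 14. Dichloroketene F6 (from Cl3CCOCl and Zn–Cu couple, Et2O/DME, rt) should add with the same orientation to give 2-{[3-bromo-2,4,6-tris(benzyloxy)-5-methylphenyl]methyl}-4,4-dichloro-3-(propan-2-yloxy)cyclobut-2-en-1-one F7. Reductive dechlorination (Zn dust, AcOH, TMEDA, EtOH, 0 °C) should come back to the route at cyclobutenone 15.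

3. Step 12. The nitrilium electrophile may not reach the hindered carbon 1 of ring A, leaving O-imidate formation, acid-promoted loss of benzyl groups or acid cleavage of the diarylmethane bridge as the main processes. Fallback: form the C–acyl bond by O-acylation and rearrangement. It sets out from 25. Esterification (PrCOCl, Et3N, DMAP, CH2Cl2, 0 °C) should give 4-{[3-acetyl-2,4,6-tris(benzyloxy)-5-methylphenyl]methyl}-3-methoxy-2-methyl-5-(propan-2-yloxy)phenyl butanoate F8. Fries rearrangement (Sc(OTf)3 cat., PhMe, 100 °C), for which carbon 1 of ring A is the only open ortho or para position, should come back to the route at 27.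

**Further compounds**

F1 | step 10 | 3-[3-bromo-2,4,6-tris(benzyloxy)-5-methylphenyl]-N-methoxy-N-methylpropanamide | CON(C)C(=O)CCc1c(OCc2ccccc2)c(Br)c(OCc2ccccc2)c(C)c1OCc1ccccc1
F2 | step 10 | 1-(propan-2-yloxy)vinyllithium | [Li]C(=C)OC(C)C
F3 | step 10 | 5-[3-bromo-2,4,6-tris(benzyloxy)-5-methylphenyl]-2-(propan-2-yloxy)pent-1-en-3-one | C=C(OC(C)C)C(=O)CCc1c(OCc2ccccc2)c(Br)c(OCc2ccccc2)c(C)c1OCc1ccccc1
F4 | step 10 | 3-{[3-bromo-2,4,6-tris(benzyloxy)-5-methylphenyl]methyl}-1,1,1-trifluoro-5-(propan-2-yloxy)hex-5-ene-2,4-dione (racemic) | C=C(OC(C)C)C(=O)C(Cc1c(OCc2ccccc2)c(Br)c(OCc2ccccc2)c(C)c1OCc1ccccc1)C(=O)C(F)(F)F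
F5 | step 10 | 5-[3-bromo-2,4,6-tris(benzyloxy)-5-methylphenyl]-4-diazo-2-(propan-2-yloxy)pent-1-en-3-one | C=C(OC(C)C)C(=O)C(=[N+]=[N-])Cc1c(OCc2ccccc2)c(Br)c(OCc2ccccc2)c(C)c1OCc1ccccc1
F6 | step 8 | dichloroketene | ClC(Cl)=C=O
F7 | step 8 | 2-{[3-bromo-2,4,6-tris(benzyloxy)-5-methylphenyl]methyl}-4,4-dichloro-3-(propan-2-yloxy)cyclobut-2-en-1-one | O=C1C(Cc2c(OCc3ccccc3)c(Br)c(OCc3ccccc3)c(C)c2OCc2ccccc2)=C(OC(C)C)C1(Cl)Cl
F8 | step 12 | 4-{[3-acetyl-2,4,6-tris(benzyloxy)-5-methylphenyl]methyl}-3-methoxy-2-methyl-5-(propan-2-yloxy)phenyl butanoate | CCCC(=O)Oc1cc(OC(C)C)c(Cc2c(OCc3ccccc3)c(C(C)=O)c(OCc3ccccc3)c(C)c2OCc2ccccc2)c(OC)c1C
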